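(The constants are assumed; the flask was simulated.)

If your hunch is right that slow dissolution of the solid substrate is what costs target here, the cost must show up as time, so we reckoned it as time.

solid substrate 0.16 M; gas 32 mM (held); free enzyme 0.01 mol%; added ligand 19 µM; time 2.5 d

    free enzyme + added ligand ⇌ idle complex, settled at all times (K1 = 1.1 × 10⁶ /M)
    gas ⇌ second substrate, rate k2*(csat - [second substrate]) (k2 = 7.2 /h, csat = 32 mM)
    solid substrate ⇌ starting material, rate k3*(cs3 - [starting material]) while solid is left; crystals form when [starting material] > cs3 (cs3 = 0.10 M, k3 = 0.25 /h)
    second complex → free enzyme + target (k4 = 1500 /h)
    first complex → loaded enzyme + first product (k5 = 210 /h)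
    second substrate + loaded enzyme ⇌ second complex (K6 = 470 /M, k6 = 1.1 × 10⁵ /M/h)
    starting material + free enzyme ⇌ first complex (K7 = 3.7 /M, k7 = 1.6 × 10⁵ /M/h)

1. how much target there is at 2.5 d, in percent of the solid substrate charged
2. concentration of second substrate in solution at 6.0 h, in percent of saturation
3. the change that raises the amount of target at 2.5 d, in percent of the solid substrate charged most ("none" if none brings more than 2 percentage points) (midnight / dusk / noon / spring / none)
4. amount of target at 2.5 d, in percent of the solid substrate charged, after spring

- midnight: doubling the solubility in step 3, all else as stated
- dusk: doubling the amount of free enzyme, all else as stated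
- noon: doubling the transfer coefficient of step 2, all else as stated
- spring: doubling the dissolution coefficient of step 3, all else as stated

- given per volume of solution although it is solid: solid substrate
- at the start none of second substrate is dissolved
- at the start none of the solid substrate is in solution
- run time (flask): 2.5 d

The flask holds 16.0 µM of enzyme, with 19 µM of added ligand. Set c(starting material) at its solubility and c(second substrate) at saturation. Free enzyme then passes through the first complex with a pseudo-first-order constant 77.3 /h. The forms of the working round total 1.45 times c(free enzyme). The balance with the idle complex is a quadratic, and it gives c(free enzyme) = 2.01 µM, so the turnover is 156 µM/h.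

That is far below the 25.0 mM/h dissolution can deliver into an empty solution, so we let c(starting material) rise exponentially towards solubility. Taking the turnover in proportion to it, the integral is target = turnover × (time − lost time). The lost time, the reciprocal of the dissolution coefficient, is 4.00 h. It is 6.67% of the run, so on this reckoning slow dissolution costs little. We get 8.72 mM, or 5.45%.

Spring shortens the lost time to 2.00 h, which gives 5.64%, a gain of 0.19 percentage points. At full turnover c(second substrate) stands at 99.9% of saturation, so the gap on which noon acts is 0.0676% of saturation. Midnight raises c(starting material) by a factor of at most 1.60, which in proportion we put at 3.3 points. Dusk charges 32.0 µM of enzyme against the same ligand; the quadratic then gives 10.1 µM free, worth 22 points. We choose dusk.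

The forecast gives 5.45%, >99.9%, dusk and 5.64%, on the grounds: “This is far below the dissolution and gas-transfer limits, so solid persists”. Its lost time is 3.7 h against our 4.00 h.

The simulation gives 5.45%, 99.9%, dusk with 22 points, and 5.64% after spring, a gain of 0.19 points.

This flask has not come to rest at 2.5 d. Turnover and lost time carried to 25.0 d, ten times as long, with c(starting material) held at solubility, reckon 58.0%, and the flask holds 55.1%. Over that stretch its target goes from 5.45% to 55.1%, its solid substrate from 32.4% to 0%, and its starting material from 62.1% to 44.9%.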